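**Plan**

- Labdane numbering is used: ring A = C1–C5 + C10, ring B = C5–C10, C17 = ester carbon on C8, C11–C16 = side chain. Ring B is a cyclohexene whose C6=C7 bond lies opposite the C9–C10 bond and whose four sp3 atoms (C5, C10, C9, C8) are all stereogenic, which is a Diels–Alder retron.
- Cuts, in retrosynthetic order: O–acetyl at C16; C12–C13 (B-alkyl Suzuki–Miyaura coupling); C5–C10 and C8–C9 together (intramolecular Diels–Alder reaction); C1–C10 (B-alkyl Suzuki–Miyaura coupling); C7≡C8 semi-reduction; C6–C7 (Sonogashira coupling); C5=C6 (Takai olefination).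
- Forward: an acyclic, achiral triene is built from 2,2-dimethylpent-4-enal. One cycloaddition closes ring B and, through the C1–C4 tether, ring A. The side chain is attached last.
- Helpers: the C11 carbonyl carrying an (R)-4-benzyloxazolidinone activates C9=C10 and is later turned into the C11 methylene (via a vinyl group). C17 is held as CH2OTBS so that the diene stays electron-rich, and is oxidised afterwards.
- Stereochemistry: C5, C8, C9 and C10 all arise in the cycloaddition. The absolute sense comes from the auxiliary, the trans ring fusion from the endo mode, and C8 from the Z diene terminus. The side-chain alkene geometry comes from anti hydroiodination and a retentive coupling.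

Key step: step 6

Remark: (2E)-3-iodobut-2-enoic acid (6) is taken as a purchased compound; if it is not, it is one hydroiodination step from but-2-ynoic acid under equilibrating conditions.

**Route**

Step 1
Reactants: 1 2,2-dimethylpent-4-enal
Product: 2 (1E)-1-iodo-3,3-dimethylhexa-1,5-diene
Conditions: CrCl2 (6 equiv), CHI3 (2 equiv), THF/dioxane, 0 °C to rt
Reagents that add atoms: iodoform, IC(I)I
Why: Takai olefination of the non-enolisable, hindered aldehyde with the geminal dichromium species from CHI3 and CrCl2 should give the E vinyl iodide (C5=C6), which fixes the geometry of the tether-bearing diene terminus and leaves the terminal alkene untouched.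

Step 2
Reactants: 2 (1E)-1-iodo-3,3-dimethylhexa-1,5-diene; 3 tert-butyl(dimethyl)(prop-2-yn-1-yloxy)silane
Product: 4 tert-butyl{[(4E)-6,6-dimethylnona-4,8-dien-2-yn-1-yl]oxy}dimethylsilane
Conditions: Pd(PPh3)2Cl2 (3 mol %), CuI (6 mol %), Et3N, THF, rt
Reagents that add atoms: none
Why: Sonogashira coupling of a vinyl iodide with a terminal alkyne proceeds with retention of the E geometry under conditions that spare the silyl ether and the terminal alkene.

Step 3
Reactants: 4 tert-butyl{[(4E)-6,6-dimethylnona-4,8-dien-2-yn-1-yl]oxy}dimethylsilane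
Product: 5 tert-butyl{[(2Z,4E)-6,6-dimethylnona-2,4,8-trien-1-yl]oxy}dimethylsilane
Conditions: Zn dust activated with Cu(OAc)2 and AgNO3, MeOH/H2O (1:1), 40 °C
Reagents that add atoms: none
Why: Boland semi-reduction reduces only the conjugated alkyne by syn delivery of two hydrogens, which should set the Z geometry of C7=C8 without touching the isolated terminal alkene or the E double bond.

Step 4
Reactants: 6 (2E)-3-iodobut-2-enoic acid; 7 (4R)-4-benzyl-1,3-oxazolidin-2-one
Product: 10 (4R)-4-benzyl-3-[(2E)-3-iodobut-2-enoyl]-1,3-oxazolidin-2-one, via acid chloride 8 (not isolated), via lithium oxazolidinide 9 (not isolated)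
Conditions: 6, (COCl)2, cat. DMF, CH2Cl2, 0 °C to rt, evaporate; 7, n-BuLi, THF, −78 °C; combine, −78 to 0 °C
Reagents that add atoms: none
Why: N-acylation of the lithiated oxazolidinone by the acid chloride (Evans imide formation) is fast at low temperature, and because no amine is present the β-iodoenoyl unit should keep its E geometry.

Step 5
Reactants: 5 tert-butyl{[(2Z,4E)-6,6-dimethylnona-2,4,8-trien-1-yl]oxy}dimethylsilane; 10 (4R)-4-benzyl-3-[(2E)-3-iodobut-2-enoyl]-1,3-oxazolidin-2-one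
Product: 12 (4R)-4-benzyl-3-[(2E,8E,10Z)-12-{[tert-butyl(dimethyl)silyl]oxy}-3,7,7-trimethyldodeca-2,8,10-trienoyl]-1,3-oxazolidin-2-one, via B-alkyl-9-BBN 11 (not isolated)
Conditions: 5, 9-BBN (1.1 equiv), THF, 0 °C to rt; then 10, PdCl2(dppf) (5 mol %), AsPh3, K3PO4 (aq), DMF, rt
Reagents that add atoms: none
Why: 9-BBN hydroborates the monosubstituted terminal alkene much faster than the conjugated 1,2-disubstituted diene, and B-alkyl Suzuki–Miyaura coupling with the β-iodoenoyl imide forms C1–C10 with retention, which should give the E trisubstituted dienophile.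

Step 6
Reactants: 12 (4R)-4-benzyl-3-[(2E,8E,10Z)-12-{[tert-butyl(dimethyl)silyl]oxy}-3,7,7-trimethyldodeca-2,8,10-trienoyl]-1,3-oxazolidin-2-one
Product: 13 (4R)-4-benzyl-3-{[(1R,2S,4aR,8aR)-2-({[tert-butyl(dimethyl)silyl]oxy}methyl)-5,5,8a-trimethyl-1,2,4a,5,6,7,8,8a-octahydronaphthalen-1-yl]carbonyl}-1,3-oxazolidin-2-one
Conditions: Me2AlCl (2.0 equiv), CH2Cl2, −30 to 0 °C; aq Rochelle salt
Reagents that add atoms: none
Why: Me2AlCl turns the imide into the cationic chelate [imide·AlMe2]+, locked s-cis, and the tethered (8E,10Z)-diene adds across C9=C10 in a normal-demand, asynchronous [4+2] cycloaddition in which the C5–C10 bond runs ahead; the closest known reaction type is the Lewis acid promoted intramolecular Diels–Alder reaction of trienoyl oxazolidinones (type 1, 1,7,9-decatriene series). Ring B closes by the suprafacial [4+2] addition itself, and ring A closes in the same event as the four-carbon tether C1–C4 folds chair-like while C5–C10 forms, helped by the gem-dimethyl group at C4. The absolute configuration at C9 and C10 comes from the (R)-benzyl group of the auxiliary, which covers the Si face of C9 so that the diene adds to the Re face. The trans ring fusion (C5/C10) comes from the endo transition state with the chelated acyl group under the diene, the cis relation of the C10 methyl group and C11 from the E dienophile, and the C8 configuration from the Z geometry of C7=C8, whose inside CH2OTBS group ends cis to H5 and trans to the C9 acyl group. The step needs endo over exo addition and one π-face; the chelate and the benzyl group secure these, and the inside substituent adds to the endo preference because in the exo array it would lie over the acyl group.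

Step 7
Reactants: 13 (4R)-4-benzyl-3-{[(1R,2S,4aR,8aR)-2-({[tert-butyl(dimethyl)silyl]oxy}methyl)-5,5,8a-trimethyl-1,2,4a,5,6,7,8,8a-octahydronaphthalen-1-yl]carbonyl}-1,3-oxazolidin-2-one
Product: 14 [(1R,2S,4aR,8aR)-2-({[tert-butyl(dimethyl)silyl]oxy}methyl)-5,5,8a-trimethyl-1,2,4a,5,6,7,8,8a-octahydronaphthalen-1-yl]methanol
Conditions: LiBH4, MeOH (2 equiv), THF/Et2O, 0 °C
Reagents that add atoms: none
Why: Reductive cleavage of the N-acyloxazolidinone with LiBH4 delivers hydride to the exocyclic carbonyl, which should release the C11 primary alcohol and the recoverable auxiliary without touching the silyl ether or the ring alkene.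

Step 8
Reactants: 14 [(1R,2S,4aR,8aR)-2-({[tert-butyl(dimethyl)silyl]oxy}methyl)-5,5,8a-trimethyl-1,2,4a,5,6,7,8,8a-octahydronaphthalen-1-yl]methanol
Product: 15 (1R,2S,4aR,8aR)-2-({[tert-butyl(dimethyl)silyl]oxy}methyl)-5,5,8a-trimethyl-1,2,4a,5,6,7,8,8a-octahydronaphthalene-1-carbaldehyde
Conditions: Dess–Martin periodinane, CH2Cl2, 0 °C to rt
Reagents that add atoms: none
Why: Dess–Martin oxidation of the primary alcohol is non-basic, so the C11 aldehyde should form without epimerisation at C9, where the equatorial aldehyde is in any case the stable epimer.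

Step 9
Reactants: 15 (1R,2S,4aR,8aR)-2-({[tert-butyl(dimethyl)silyl]oxy}methyl)-5,5,8a-trimethyl-1,2,4a,5,6,7,8,8a-octahydronaphthalene-1-carbaldehyde
Product: 16 tert-butyl{[(1R,2S,4aR,8aS)-1-ethenyl-5,5,8a-trimethyl-1,2,4a,5,6,7,8,8a-octahydronaphthalen-2-yl]methoxy}dimethylsilane
Conditions: Ph3PCH3Br, KHMDS, THF, 0 °C; then 15, −78 °C to rt
Reagents that add atoms: methyltriphenylphosphonium bromide, C[P+](c1ccccc1)(c1ccccc1)c1ccccc1.[Br-]
Why: Wittig methylenation with the small unstabilised ylide should convert the hindered aldehyde into the vinyl group (C11=C12), and addition at low temperature limits enolisation at C9.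

Step 10
Reactants: 16 tert-butyl{[(1R,2S,4aR,8aS)-1-ethenyl-5,5,8a-trimethyl-1,2,4a,5,6,7,8,8a-octahydronaphthalen-2-yl]methoxy}dimethylsilane
Product: 17 [(1R,2S,4aR,8aS)-1-ethenyl-5,5,8a-trimethyl-1,2,4a,5,6,7,8,8a-octahydronaphthalen-2-yl]methanol
Conditions: TBAF, THF, 0 °C to rt
Reagents that add atoms: none
Why: Fluoride desilylation of the primary TBS ether should free the C17 alcohol, and no other fluoride- or base-sensitive group is present at this stage.

Step 11
Reactants: 17 [(1R,2S,4aR,8aS)-1-ethenyl-5,5,8a-trimethyl-1,2,4a,5,6,7,8,8a-octahydronaphthalen-2-yl]methanol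
Product: 19 (1R,2S,4aR,8aS)-1-ethenyl-5,5,8a-trimethyl-1,2,4a,5,6,7,8,8a-octahydronaphthalene-2-carboxylic acid, via aldehyde 18 (not isolated)
Conditions: TEMPO (20 mol %), PhI(OAc)2 (2.5 equiv), MeCN/H2O (1:1), rt
Reagents that add atoms: water, O
Why: TEMPO-catalysed oxidation with PhI(OAc)2 in aqueous acetonitrile takes the primary alcohol through the aldehyde hydrate to the acid under near-neutral conditions, so the β,γ-unsaturated C8 centre should neither epimerise nor move into conjugation and both alkenes are spared.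

Step 12
Reactants: 19 (1R,2S,4aR,8aS)-1-ethenyl-5,5,8a-trimethyl-1,2,4a,5,6,7,8,8a-octahydronaphthalene-2-carboxylic acid
Product: 20 methyl (1R,2S,4aR,8aS)-1-ethenyl-5,5,8a-trimethyl-1,2,4a,5,6,7,8,8a-octahydronaphthalene-2-carboxylate
Conditions: TMSCHN2, PhMe/MeOH (4:1), 0 °C
Reagents that add atoms: trimethylsilyldiazomethane, C[Si](C)(C)C=[N+]=[N-]
Why: Esterification with trimethylsilyldiazomethane and methanol methylates the acid under neutral conditions, with no base that could enolise C8.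

Step 13
Reactants: 21 methyl 4-hydroxybut-2-ynoate
Product: 22 methyl (2Z)-4-hydroxy-3-iodobut-2-enoate
Conditions: NaI, AcOH, 70 °C
Reagents that add atoms: sodium iodide, [Na+].[I-]
Why: Hydroiodination of the ynoate is a conjugate addition of iodide followed by anti protonation, which should give the Z β-iodoenoate (iodine cis to the ester); it cannot lactonise because the hydroxymethyl group is trans to the ester.

Step 14
Reactants: 20 methyl (1R,2S,4aR,8aS)-1-ethenyl-5,5,8a-trimethyl-1,2,4a,5,6,7,8,8a-octahydronaphthalene-2-carboxylate; 22 methyl (2Z)-4-hydroxy-3-iodobut-2-enoate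
Product: 24 methyl (1R,2S,4aR,8aS)-1-[(3E)-3-(hydroxymethyl)-5-methoxy-5-oxopent-3-en-1-yl]-5,5,8a-trimethyl-1,2,4a,5,6,7,8,8a-octahydronaphthalene-2-carboxylate, via B-alkyl-9-BBN 23 (not isolated)
Conditions: 20, 9-BBN (1.5 equiv), THF, rt; then aq K3PO4, 22, PdCl2(dppf) (5 mol %), AsPh3, DMF, rt
Reagents that add atoms: none
Why: 9-BBN adds only to the monosubstituted vinyl group (the ring alkene is 1,2-disubstituted and hindered, the ester inert), and B-alkyl Suzuki–Miyaura coupling with the Z iodoenoate forms C12–C13 with retention, which should place the chain cis to the ester as the target requires.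

Step 15
Reactants: 24 methyl (1R,2S,4aR,8aS)-1-[(3E)-3-(hydroxymethyl)-5-methoxy-5-oxopent-3-en-1-yl]-5,5,8a-trimethyl-1,2,4a,5,6,7,8,8a-octahydronaphthalene-2-carboxylate
Product: 25 methyl (1R,2S,4aR,8aS)-1-[(3E)-3-(acetoxymethyl)-5-methoxy-5-oxopent-3-en-1-yl]-5,5,8a-trimethyl-1,2,4a,5,6,7,8,8a-octahydronaphthalene-2-carboxylate
Conditions: Ac2O, pyridine, DMAP (cat.), CH2Cl2, 0 °C to rt
Reagents that add atoms: acetic anhydride, CC(=O)OC(C)=O
Why: DMAP-catalysed acetylation of the only hydroxyl group should give the allylic acetate under conditions too mild to enolise the C8 ester.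

**Compound list**

1 | 2,2-dimethylpent-4-enal | C=CCC(C)(C)C=O | starting material
2 | (1E)-1-iodo-3,3-dimethylhexa-1,5-diene | C=CCC(C)(C)/C=C/I | intermediate
3 | tert-butyl(dimethyl)(prop-2-yn-1-yloxy)silane | C#CCO[Si](C)(C)C(C)(C)C | starting material
4 | tert-butyl{[(4E)-6,6-dimethylnona-4,8-dien-2-yn-1-yl]oxy}dimethylsilane | C=CCC(C)(C)/C=C/C#CCO[Si](C)(C)C(C)(C)C | intermediate
5 | tert-butyl{[(2Z,4E)-6,6-dimethylnona-2,4,8-trien-1-yl]oxy}dimethylsilane | C=CCC(C)(C)/C=C/C=C\CO[Si](C)(C)C(C)(C)C | intermediate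
6 | (2E)-3-iodobut-2-enoic acid | C/C(I)=C\C(=O)O | starting material
7 | (4R)-4-benzyl-1,3-oxazolidin-2-one | O=C1N[C@H](Cc2ccccc2)CO1 | starting material
8 | (2E)-3-iodobut-2-enoyl chloride | C/C(I)=C\C(=O)Cl | intermediate
9 | lithium (4R)-4-benzyl-2-oxo-1,3-oxazolidin-3-ide | [Li+].O=C1[N-][C@H](Cc2ccccc2)CO1 | intermediate
10 | (4R)-4-benzyl-3-[(2E)-3-iodobut-2-enoyl]-1,3-oxazolidin-2-one | C/C(I)=C\C(=O)N1[C@H](Cc2ccccc2)COC1=O | intermediate
11 | 9-[(5E,7Z)-9-{[tert-butyl(dimethyl)silyl]oxy}-4,4-dimethylnona-5,7-dien-1-yl]-9-borabicyclo[3.3.1]nonane | CC(C)(C)[Si](C)(C)OC/C=C\C=C\C(C)(C)CCCB1C2CCCC1CCC2 | intermediate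
12 | (4R)-4-benzyl-3-[(2E,8E,10Z)-12-{[tert-butyl(dimethyl)silyl]oxy}-3,7,7-trimethyldodeca-2,8,10-trienoyl]-1,3-oxazolidin-2-one | CC(C)(C)[Si](C)(C)OC/C=C\C=C\C(C)(C)CCC/C(C)=C/C(=O)N1[C@H](Cc2ccccc2)COC1=O | intermediate
13 | (4R)-4-benzyl-3-{[(1R,2S,4aR,8aR)-2-({[tert-butyl(dimethyl)silyl]oxy}methyl)-5,5,8a-trimethyl-1,2,4a,5,6,7,8,8a-octahydronaphthalen-1-yl]carbonyl}-1,3-oxazolidin-2-one | O=C1OC[C@@H](Cc2ccccc2)N1C(=O)[C@@H]1[C@@H](CO[Si](C)(C)C(C)(C)C)C=C[C@@H]2C(C)(C)CCC[C@@]12C | intermediate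
14 | [(1R,2S,4aR,8aR)-2-({[tert-butyl(dimethyl)silyl]oxy}methyl)-5,5,8a-trimethyl-1,2,4a,5,6,7,8,8a-octahydronaphthalen-1-yl]methanol | OC[C@@H]1[C@@H](CO[Si](C)(C)C(C)(C)C)C=C[C@@H]2C(C)(C)CCC[C@@]12C | intermediate
15 | (1R,2S,4aR,8aR)-2-({[tert-butyl(dimethyl)silyl]oxy}methyl)-5,5,8a-trimethyl-1,2,4a,5,6,7,8,8a-octahydronaphthalene-1-carbaldehyde | O=C[C@@H]1[C@@H](CO[Si](C)(C)C(C)(C)C)C=C[C@@H]2C(C)(C)CCC[C@@]12C | intermediate
16 | tert-butyl{[(1R,2S,4aR,8aS)-1-ethenyl-5,5,8a-trimethyl-1,2,4a,5,6,7,8,8a-octahydronaphthalen-2-yl]methoxy}dimethylsilane | C=C[C@@H]1[C@@H](CO[Si](C)(C)C(C)(C)C)C=C[C@@H]2C(C)(C)CCC[C@@]12C | intermediate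
17 | [(1R,2S,4aR,8aS)-1-ethenyl-5,5,8a-trimethyl-1,2,4a,5,6,7,8,8a-octahydronaphthalen-2-yl]methanol | C=C[C@@H]1[C@@H](CO)C=C[C@@H]2C(C)(C)CCC[C@@]12C | intermediate
18 | (1R,2S,4aR,8aS)-1-ethenyl-5,5,8a-trimethyl-1,2,4a,5,6,7,8,8a-octahydronaphthalene-2-carbaldehyde | C=C[C@@H]1[C@@H](C=O)C=C[C@@H]2C(C)(C)CCC[C@@]12C | intermediate
19 | (1R,2S,4aR,8aS)-1-ethenyl-5,5,8a-trimethyl-1,2,4a,5,6,7,8,8a-octahydronaphthalene-2-carboxylic acid | C=C[C@@H]1[C@@H](C(=O)O)C=C[C@@H]2C(C)(C)CCC[C@@]12C | intermediate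
20 | methyl (1R,2S,4aR,8aS)-1-ethenyl-5,5,8a-trimethyl-1,2,4a,5,6,7,8,8a-octahydronaphthalene-2-carboxylate | C=C[C@@H]1[C@@H](C(=O)OC)C=C[C@@H]2C(C)(C)CCC[C@@]12C | intermediate
21 | methyl 4-hydroxybut-2-ynoate | COC(=O)C#CCO | starting material
22 | methyl (2Z)-4-hydroxy-3-iodobut-2-enoate | COC(=O)/C=C(\I)CO | intermediate
23 | methyl (1R,2S,4aR,8aS)-1-[2-(9-borabicyclo[3.3.1]nonan-9-yl)ethyl]-5,5,8a-trimethyl-1,2,4a,5,6,7,8,8a-octahydronaphthalene-2-carboxylate | C1CC2CCCC(C1)B2CC[C@@H]1[C@@H](C(=O)OC)C=C[C@@H]2C(C)(C)CCC[C@@]12C | intermediate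
24 | methyl (1R,2S,4aR,8aS)-1-[(3E)-3-(hydroxymethyl)-5-methoxy-5-oxopent-3-en-1-yl]-5,5,8a-trimethyl-1,2,4a,5,6,7,8,8a-octahydronaphthalene-2-carboxylate | COC(=O)/C=C(\CC[C@@H]1[C@@H](C(=O)OC)C=C[C@@H]2C(C)(C)CCC[C@@]12C)CO | intermediate
25 | methyl (1R,2S,4aR,8aS)-1-[(3E)-3-(acetoxymethyl)-5-methoxy-5-oxopent-3-en-1-yl]-5,5,8a-trimethyl-1,2,4a,5,6,7,8,8a-octahydronaphthalene-2-carboxylate | COC(=O)/C=C(\CC[C@@H]1[C@@H](C(=O)OC)C=C[C@@H]2C(C)(C)CCC[C@@]12C)COC(C)=O | target

**Step count**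

Total: 15 steps. Longest linear sequence: 13 steps (steps 1, 2, 3, 5, 6, 7, 8, 9, 10, 11, 12, 14, 15).

**Steps most likely to fail**

Step 6. The inside CH2OTBS group of the Z diene resists the s-cis arrangement, and the dienophile must form a quaternary centre next to C4. Cycloaddition may therefore be slow enough for Lewis acid induced Z-to-E isomerisation, ionisation of the dienyl silyl ether, or loss of endo and facial control at the higher temperature then needed to overtake ring closure. The fallback sets out from 2 and comes back at 18.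
- Vinyl iodide 2 is joined by Suzuki–Miyaura coupling (Pd(PPh3)4, aq K3PO4, THF) to purchased (E)-3-{[tert-butyl(dimethyl)silyl]oxy}prop-1-enylboronic acid pinacol ester to give the (2E,4E)-dienyl silyl ether F1.
- Hydroboration to the B-alkyl-9-BBN F2 and coupling with 10 as in step 5 should give the all-E trienimide F3.
- Me2AlCl-promoted cycloaddition of F3, the diene geometry with the closest precedent, should give the C8-epimeric adduct F4 with the same sense at C5, C9 and C10.
- The chemistry of steps 7 to 10 then gives the alcohol F5, the aldehyde F6, the vinyl compound F7 and the C17 alcohol F8, and Dess–Martin oxidation gives the axial aldehyde F9.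
- Brief treatment of F9 with DBU (CH2Cl2, 0 °C) should epimerise C8 to the equatorial aldehyde 18, driven by relief of the 1,3-diaxial contact with the C10 methyl group. Aldehyde 18 is oxidised at once (NaClO2, NaH2PO4, 2-methylbut-2-ene) to 19.
- The weak point of this fallback is that the double bond may move into conjugation during the epimerisation.

Step 7. The exocyclic carbonyl is flanked by the quaternary C10, so hydride may attack the ring carbonyl of the auxiliary instead and open the oxazolidinone. The fallback sets out from 13 and comes back at 15. Imide 13 is opened with LiSEt (EtSH, n-BuLi, THF, 0 °C), a small nucleophile that is selective for the exocyclic carbonyl, to give the S-ethyl thioester F10. Fukuyama reduction (Et3SiH, Pd/C, acetone) then gives aldehyde 15 directly.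

Step 14. Transmetalation of the hindered B-alkyl group may be slow, and the aqueous base may epimerise C8 or move the C6=C7 bond into conjugation. The fallback sets out from 20 and comes back at 24. Borane 23 is oxidised (NaBO3·4H2O) to the primary alcohol F11, which is converted (I2, PPh3, imidazole) into the iodide F12. Zinc insertion (Zn, LiCl, THF) gives the alkylzinc iodide F13, and base-free Negishi coupling with 22 (Pd(OAc)2, SPhos, THF, rt) should give 24.

**Further compounds**

F1 | step 6 | tert-butyl{[(2E,4E)-6,6-dimethylnona-2,4,8-trien-1-yl]oxy}dimethylsilane | C=CCC(C)(C)/C=C/C=C/CO[Si](C)(C)C(C)(C)C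
F2 | step 6 | 9-[(5E,7E)-9-{[tert-butyl(dimethyl)silyl]oxy}-4,4-dimethylnona-5,7-dien-1-yl]-9-borabicyclo[3.3.1]nonane | CC(C)(C)[Si](C)(C)OC/C=C/C=C/C(C)(C)CCCB1C2CCCC1CCC2
F3 | step 6 | (4R)-4-benzyl-3-[(2E,8E,10E)-12-{[tert-butyl(dimethyl)silyl]oxy}-3,7,7-trimethyldodeca-2,8,10-trienoyl]-1,3-oxazolidin-2-one | CC(C)(C)[Si](C)(C)OC/C=C/C=C/C(C)(C)CCC/C(C)=C/C(=O)N1[C@H](Cc2ccccc2)COC1=O
F4 | step 6 | (4R)-4-benzyl-3-{[(1R,2R,4aR,8aR)-2-({[tert-butyl(dimethyl)silyl]oxy}methyl)-5,5,8a-trimethyl-1,2,4a,5,6,7,8,8a-octahydronaphthalen-1-yl]carbonyl}-1,3-oxazolidin-2-one | O=C1OC[C@@H](Cc2ccccc2)N1C(=O)[C@@H]1[C@H](CO[Si](C)(C)C(C)(C)C)C=C[C@@H]2C(C)(C)CCC[C@@]12C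
F5 | step 6 | [(1R,2R,4aR,8aR)-2-({[tert-butyl(dimethyl)silyl]oxy}methyl)-5,5,8a-trimethyl-1,2,4a,5,6,7,8,8a-octahydronaphthalen-1-yl]methanol | OC[C@@H]1[C@H](CO[Si](C)(C)C(C)(C)C)C=C[C@@H]2C(C)(C)CCC[C@@]12C
F6 | step 6 | (1R,2R,4aR,8aR)-2-({[tert-butyl(dimethyl)silyl]oxy}methyl)-5,5,8a-trimethyl-1,2,4a,5,6,7,8,8a-octahydronaphthalene-1-carbaldehyde | O=C[C@@H]1[C@H](CO[Si](C)(C)C(C)(C)C)C=C[C@@H]2C(C)(C)CCC[C@@]12C
F7 | step 6 | tert-butyl{[(1R,2R,4aR,8aS)-1-ethenyl-5,5,8a-trimethyl-1,2,4a,5,6,7,8,8a-octahydronaphthalen-2-yl]methoxy}dimethylsilane | C=C[C@@H]1[C@H](CO[Si](C)(C)C(C)(C)C)C=C[C@@H]2C(C)(C)CCC[C@@]12C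
F8 | step 6 | [(1R,2R,4aR,8aS)-1-ethenyl-5,5,8a-trimethyl-1,2,4a,5,6,7,8,8a-octahydronaphthalen-2-yl]methanol | C=C[C@@H]1[C@H](CO)C=C[C@@H]2C(C)(C)CCC[C@@]12C
F9 | step 6 | (1R,2R,4aR,8aS)-1-ethenyl-5,5,8a-trimethyl-1,2,4a,5,6,7,8,8a-octahydronaphthalene-2-carbaldehyde | C=C[C@@H]1[C@H](C=O)C=C[C@@H]2C(C)(C)CCC[C@@]12C
F10 | step 7 | S-ethyl (1R,2S,4aR,8aR)-2-({[tert-butyl(dimethyl)silyl]oxy}methyl)-5,5,8a-trimethyl-1,2,4a,5,6,7,8,8a-octahydronaphthalene-1-carbothioate | CCSC(=O)[C@@H]1[C@@H](CO[Si](C)(C)C(C)(C)C)C=C[C@@H]2C(C)(C)CCC[C@@]12C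
F11 | step 14 | methyl (1R,2S,4aR,8aS)-1-(2-hydroxyethyl)-5,5,8a-trimethyl-1,2,4a,5,6,7,8,8a-octahydronaphthalene-2-carboxylate | OCC[C@@H]1[C@@H](C(=O)OC)C=C[C@@H]2C(C)(C)CCC[C@@]12C
F12 | step 14 | methyl (1R,2S,4aR,8aS)-1-(2-iodoethyl)-5,5,8a-trimethyl-1,2,4a,5,6,7,8,8a-octahydronaphthalene-2-carboxylate | ICC[C@@H]1[C@@H](C(=O)OC)C=C[C@@H]2C(C)(C)CCC[C@@]12C
F13 | step 14 | iodo{2-[(1R,2S,4aR,8aS)-2-(methoxycarbonyl)-5,5,8a-trimethyl-1,2,4a,5,6,7,8,8a-octahydronaphthalen-1-yl]ethyl}zinc | I[Zn]CC[C@@H]1[C@@H](C(=O)OC)C=C[C@@H]2C(C)(C)CCC[C@@]12C
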